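**Synthesis proposal for 2-hydroxy-4-[(4-hydroxy-2-methoxy-6-propylbenzoyl)oxy]-6-propylbenzoic acid (CNP0147807.0)**

1. Cuts: after removal of three benzyl groups and the ring B methyl ether, the target is cut at the depside C–O bond (ring B carboxyl carbon to O-4 of ring A) and at the C-1'–C-6' bond of ring B. Ring B thereby unravels into a 3,5,7-trioxodecanoyl chain, and this into an acylketene masked as a diketo-dioxinone.
2. Enabling feature: the depside carbonyl is C-1 of that chain and C-2 to C-7 map onto C-1' to C-6' of ring B (the C-3 and C-5 carbonyls become O-2' and O-4', C-7 carries the propyl group). Ring A has the same 2,4-dioxygenated 6-propylbenzoate pattern, so one diketo-dioxinone builds both rings.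
3. Forward order: the dioxinone is acylated with acetyl chloride and then with the butanoyl Weinreb amide. Ring A is folded first, by amine-promoted aldol aromatization of the diketo-dioxinone to its benzodioxinone, which benzyl alcohol opens to the benzyl ester; the 2-OH is then benzylated behind a temporary 4-O-allyl ether. A second portion of the diketo-dioxinone is unmasked as the acylketene and joined to the freed 4-OH, and ring B is closed last on that aryl ester.
4. End game: benzylation of the free 4'-OH, methylation of the hydrogen-bonded 2'-OH, then hydrogenolysis of all three benzyl groups.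
5. Stereochemistry: none to set. The target has no stereocentre and no stereogenic double bond, and the two sp3 centres of the aldol intermediates vanish on aromatization.

Key step: step 9

Remark on the chemistry: unprimed locants refer to ring A (the ring that ends with the free carboxylic acid), primed locants to ring B (the acyl ring); chain locants C-1 to C-10 refer to the trioxodecanoyl chain.

**Route**

Step 1
Reactants: 1 2,2,6-trimethyl-4H-1,3-dioxin-4-one; 2 acetyl chloride
Product: 3 2,2-dimethyl-6-(2-oxopropyl)-4H-1,3-dioxin-4-one
Conditions: 1 (2 equiv), LiN(SiMe3)2 (2 equiv), THF, −78 °C; then 2 (1 equiv), −78 °C; aq. HCl work-up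
Reagents that add atoms: none
Why: LiN(SiMe3)2 deprotonates the 6-methyl group of 1 to the cross-conjugated dienolate, which is C-acylated at that carbon by the acid chloride (crossed Claisen-type acylation of a vinylogous ester enolate), the dienolate being used in excess because 3 is more acidic than 1.

Step 2
Reactants: 4 butanoyl chloride
Product: 5 N-methoxy-N-methylbutanamide
Conditions: MeNHOMe·HCl, K2CO3, CH2Cl2–H2O, 0 °C to rt
Reagents that add atoms: N,O-dimethylhydroxylamine hydrochloride, CNOC.Cl
Why: Schotten–Baumann acylation of the amine gives the Weinreb amide, an acyl donor that stops at the ketone stage in the next step.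

Step 3
Reactants: 3 2,2-dimethyl-6-(2-oxopropyl)-4H-1,3-dioxin-4-one; 5 N-methoxy-N-methylbutanamide
Product: 6 6-(2,4-dioxoheptyl)-2,2-dimethyl-4H-1,3-dioxin-4-one
Conditions: LiN(iPr)2 (2.2 equiv), THF, −78 °C; then 5, −78 to −40 °C; aq. HCl work-up
Reagents that add atoms: none
Why: LiN(iPr)2 forms the dianion of 3 (first at the doubly activated CH2, then at the terminal CH3), and the more basic terminal carbanion attacks the Weinreb amide in a crossed Claisen condensation whose chelated tetrahedral adduct prevents a second addition.

Step 4
Reactants: 6 6-(2,4-dioxoheptyl)-2,2-dimethyl-4H-1,3-dioxin-4-one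
Product: 8 7-hydroxy-2,2-dimethyl-5-propyl-4H-1,3-benzodioxin-4-one, via cyclic aldol adduct 7 (not isolated)
Conditions: Et3N, CH2Cl2, rt; then HCl in 1,4-dioxane, rt
Reagents that add atoms: none
Why: Et3N enolizes the activated CH2 beside the dioxinone ring to a vinylogous enolate whose ring C-5 adds to the propyl ketone in an intramolecular aldol reaction (7), and acid completes the dehydration and enolization to the resorcylate acetonide, a known base-mediated cycloaromatization of diketo-dioxinones that keeps the dioxinone ring closed and generates no ketene.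

Step 5
Reactants: 8 7-hydroxy-2,2-dimethyl-5-propyl-4H-1,3-benzodioxin-4-one
Product: 9 benzyl 2,4-dihydroxy-6-propylbenzoate
Conditions: BnOH (excess), Cs2CO3 (2.5 equiv), THF, 60 °C; aq. HCl work-up
Reagents that add atoms: benzyl alcohol, OCc1ccccc1
Why: alkoxide transesterification of a salicylate acetonide, in which benzyloxide adds to the lactone carbonyl and the ring-opened hemiketal expels acetone irreversibly, so the benzyl ester and the 2-OH are released together.

Step 6
Reactants: 9 benzyl 2,4-dihydroxy-6-propylbenzoate
Product: 10 benzyl 2-hydroxy-4-(prop-2-en-1-yloxy)-6-propylbenzoate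
Conditions: allyl bromide (1.05 equiv), K2CO3, acetone, rt
Reagents that add atoms: allyl bromide, C=CCBr
Why: Williamson etherification with a weak base alkylates only the more acidic, free 4-OH, because the 2-OH is held in a hydrogen bond to the ester carbonyl.

Step 7
Reactants: 10 benzyl 2-hydroxy-4-(prop-2-en-1-yloxy)-6-propylbenzoate
Product: 11 benzyl 2-(benzyloxy)-4-(prop-2-en-1-yloxy)-6-propylbenzoate
Conditions: BnBr, K2CO3, DMF, 60 °C
Reagents that add atoms: benzyl bromide, BrCc1ccccc1
Why: with O-4 blocked, the chelated 2-OH is benzylated under more forcing Williamson conditions, still far below the temperature at which the allyl aryl ether would undergo Claisen rearrangement.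

Step 8
Reactants: 11 benzyl 2-(benzyloxy)-4-(prop-2-en-1-yloxy)-6-propylbenzoate
Product: 12 benzyl 2-(benzyloxy)-4-hydroxy-6-propylbenzoate
Conditions: Pd(PPh3)4 (5 mol%), morpholine, THF, rt
Reagents that add atoms: none
Why: Tsuji–Trost deallylation, in which the zerovalent palladium complex ionizes the allyl aryl ether to a π-allyl complex that morpholine intercepts, leaves the benzyl ether and the benzyl ester untouched.

Step 9
Reactants: 12 benzyl 2-(benzyloxy)-4-hydroxy-6-propylbenzoate; 6 6-(2,4-dioxoheptyl)-2,2-dimethyl-4H-1,3-dioxin-4-one
Product: 16 benzyl 2-(benzyloxy)-4-[(2,4-dihydroxy-6-propylbenzoyl)oxy]-6-propylbenzoate, via acylketene 13 (not isolated), via aryl 3,5,7-trioxodecanoate 14 (not isolated), via cyclic aldol adduct 15 (not isolated)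
Conditions: 6 (1.5 equiv), PhMe, 110 °C; then Et3N, CH2Cl2, 0 °C to rt; then HCl in 1,4-dioxane, rt
Reagents that add atoms: none
Why: Proposed new method: thermal retro-[4+2] loss of acetone from 6 gives acylketene 13, the only free hydroxyl of 12 (the 4-OH, flanked by two ring hydrogens and therefore unhindered) adds to the ketene carbon to give aryl triketo ester 14, and Et3N then triggers aldol addition of the doubly activated C-2 to the C-7 ketone (15), after which acid dehydrates and enolizes to the aromatic ring. The closest known reaction type is the capture of diketo-dioxinone-derived acylketenes by aliphatic alcohols followed by aldol aromatization to alkyl resorcylates, together with the separately known acetoacetylation of phenols by dioxinone-derived acylketenes; new here is that the trap is a phenol, so the aromatization must run on an aryl ester. Ring B closes by a 6-exo-trig intramolecular aldol condensation (6-enolexo when C-2 reacts through its ester-enolate form) that forms the C-2–C-7 bond of the chain, which is C-1'–C-6' of ring B; no stereocentre survives, since both sp3 centres of 15 become sp2 on aromatization. The step needs O-acylation at a single site, which is secured because the other phenol and the acid of 12 are benzylated and because the phenols of ring B do not exist until base is added, by which time the ketene is consumed. It also needs the aldol path to win over attack of the C-5 enol oxygen on the ester carbonyl (4-hydroxy-2-pyrone with loss of the phenol) and over C-6-to-C-1 Claisen closure; a weak amine base in an aprotic solvent favours the C-2 enolate and supplies no nucleophile that could cleave the activated aryl ester. The ester between a di-ortho-substituted benzoyl group and a phenol is thus made before the ortho substituents exist, which avoids acylation with a hindered benzoic acid.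

Step 10
Reactants: 16 benzyl 2-(benzyloxy)-4-[(2,4-dihydroxy-6-propylbenzoyl)oxy]-6-propylbenzoate
Product: 17 benzyl 2-(benzyloxy)-4-{[4-(benzyloxy)-2-hydroxy-6-propylbenzoyl]oxy}-6-propylbenzoate
Conditions: BnBr (1.05 equiv), K2CO3, acetone, rt
Reagents that add atoms: benzyl bromide, BrCc1ccccc1
Why: mild Williamson benzylation selects the free 4'-OH over the 2'-OH, which is hydrogen-bonded to the depside carbonyl, by the same principle as in step 6.

Step 11
Reactants: 17 benzyl 2-(benzyloxy)-4-{[4-(benzyloxy)-2-hydroxy-6-propylbenzoyl]oxy}-6-propylbenzoate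
Product: 18 benzyl 2-(benzyloxy)-4-{[4-(benzyloxy)-2-methoxy-6-propylbenzoyl]oxy}-6-propylbenzoate
Conditions: MeI (excess), K2CO3, DMF, rt to 40 °C
Reagents that add atoms: iodomethane, CI
Why: Williamson methylation of the one remaining hydroxyl with a small electrophile in a polar aprotic solvent overcomes the chelation of the 2'-OH, while the depside ester is shielded from nucleophiles by its two ortho substituents.

Step 12
Reactants: 18 benzyl 2-(benzyloxy)-4-{[4-(benzyloxy)-2-methoxy-6-propylbenzoyl]oxy}-6-propylbenzoate
Product: 19 2-hydroxy-4-[(4-hydroxy-2-methoxy-6-propylbenzoyl)oxy]-6-propylbenzoic acid (target)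
Conditions: H2 (1 atm), Pd/C (10 wt% palladium on carbon), EtOAc, rt
Reagents that add atoms: none
Why: catalytic hydrogenolysis cleaves the benzyl ester and both benzyl aryl ethers in one operation, whereas the aryl benzoate linkage, the methyl ether and the arene rings are inert under these conditions.

**Compound list**

1 | 2,2,6-trimethyl-4H-1,3-dioxin-4-one | CC1=CC(=O)OC(C)(C)O1 | starting material
2 | acetyl chloride | CC(Cl)=O | starting material
3 | 2,2-dimethyl-6-(2-oxopropyl)-4H-1,3-dioxin-4-one | CC(=O)CC1=CC(=O)OC(C)(C)O1 | intermediate
4 | butanoyl chloride | CCCC(Cl)=O | starting material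
5 | N-methoxy-N-methylbutanamide | CCCC(=O)N(C)OC | intermediate
6 | 6-(2,4-dioxoheptyl)-2,2-dimethyl-4H-1,3-dioxin-4-one (diketo-dioxinone) | CCCC(=O)CC(=O)CC1=CC(=O)OC(C)(C)O1 | intermediate
7 | 5-hydroxy-2,2-dimethyl-5-propyl-5,6-dihydro-4H-1,3-benzodioxine-4,7(4aH)-dione (cyclic aldol adduct, not isolated; drawn as one tautomer, both sp3 centres undefined and lost on aromatization) | CCCC1(O)CC(=O)C=C2OC(C)(C)OC(=O)C21 | intermediate
8 | 7-hydroxy-2,2-dimethyl-5-propyl-4H-1,3-benzodioxin-4-one (resorcylate acetonide) | CCCc1cc(O)cc2OC(C)(C)OC(=O)c12 | intermediate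
9 | benzyl 2,4-dihydroxy-6-propylbenzoate | CCCc1cc(O)cc(O)c1C(=O)OCc1ccccc1 | intermediate
10 | benzyl 2-hydroxy-4-(prop-2-en-1-yloxy)-6-propylbenzoate | CCCc1cc(OCC=C)cc(O)c1C(=O)OCc1ccccc1 | intermediate
11 | benzyl 2-(benzyloxy)-4-(prop-2-en-1-yloxy)-6-propylbenzoate | CCCc1cc(OCC=C)cc(OCc2ccccc2)c1C(=O)OCc1ccccc1 | intermediate
12 | benzyl 2-(benzyloxy)-4-hydroxy-6-propylbenzoate | CCCc1cc(O)cc(OCc2ccccc2)c1C(=O)OCc1ccccc1 | intermediate
13 | dec-1-ene-1,3,5,7-tetrone (acylketene, not isolated) | CCCC(=O)CC(=O)CC(=O)C=C=O | intermediate
14 | benzyl 2-(benzyloxy)-6-propyl-4-[(3,5,7-trioxodecanoyl)oxy]benzoate (aryl triketo ester, not isolated) | CCCC(=O)CC(=O)CC(=O)CC(=O)Oc1cc(CCC)c(C(=O)OCc2ccccc2)c(OCc2ccccc2)c1 | intermediate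
15 | benzyl 2-(benzyloxy)-4-{[(2-hydroxy-4,6-dioxo-2-propylcyclohexyl)carbonyl]oxy}-6-propylbenzoate (cyclic aldol adduct, not isolated; mixture of stereoisomers and tautomers, both sp3 centres undefined and lost on aromatization) | CCCc1cc(OC(=O)C2C(=O)CC(=O)CC2(O)CCC)cc(OCc2ccccc2)c1C(=O)OCc1ccccc1 | intermediate
16 | benzyl 2-(benzyloxy)-4-[(2,4-dihydroxy-6-propylbenzoyl)oxy]-6-propylbenzoate | CCCc1cc(OC(=O)c2c(CCC)cc(O)cc2O)cc(OCc2ccccc2)c1C(=O)OCc1ccccc1 | intermediate
17 | benzyl 2-(benzyloxy)-4-{[4-(benzyloxy)-2-hydroxy-6-propylbenzoyl]oxy}-6-propylbenzoate | CCCc1cc(OC(=O)c2c(CCC)cc(OCc3ccccc3)cc2O)cc(OCc2ccccc2)c1C(=O)OCc1ccccc1 | intermediate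
18 | benzyl 2-(benzyloxy)-4-{[4-(benzyloxy)-2-methoxy-6-propylbenzoyl]oxy}-6-propylbenzoate | CCCc1cc(OC(=O)c2c(CCC)cc(OCc3ccccc3)cc2OC)cc(OCc2ccccc2)c1C(=O)OCc1ccccc1 | intermediate
19 | 2-hydroxy-4-[(4-hydroxy-2-methoxy-6-propylbenzoyl)oxy]-6-propylbenzoic acid | CCCc1cc(OC(=O)c2c(CCC)cc(O)cc2OC)cc(O)c1C(=O)O | target

**Step count**

Total step count: 12.
Longest linear sequence: 11 steps (steps 1, 3, 4, 5, 6, 7, 8, 9, 10, 11 and 12, from 1 to 19). Step 2 is a one-step branch, and diketo-dioxinone 6 is used twice, in steps 4 and 9.

**Steps most likely to fail**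

Step 9 (carries the label). Three things may go wrong:
- The electron-poor phenol may capture the acylketene too slowly, so that the ketene is lost by intramolecular O-cyclization.
- The aryl triketo ester may lactonize with expulsion of the phenol instead of closing by the aldol path.
- The activated aryl ester may fragment under the base.

The fallback is the classical depside esterification through a mixed trifluoroacetic anhydride, which is known chemistry. It sets out from 8. Benzylation of its only free hydroxyl (BnBr, K2CO3, acetone, rt) gives 7-(benzyloxy)-2,2-dimethyl-5-propyl-4H-1,3-benzodioxin-4-one F1. Saponification of the acetonide (KOH, DMSO–H2O, 60 °C; cold acidification) liberates 4-(benzyloxy)-2-hydroxy-6-propylbenzoic acid F2. Treatment of F2 and phenol 12 with (CF3CO)2O in toluene at rt then forms the mixed anhydride of the di-ortho-substituted acid, which ionizes to the acylium ion and acylates the 4-OH of 12; the chelated 2-OH of F2 needs no protection. The fallback comes back to the route at 17, and steps 11 and 12 follow unchanged.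

Step 5. Under the base the 7-OH of 8 is deprotonated, and donation from this phenoxide into the lactone carbonyl may slow the addition of benzyloxide. Adventitious hydroxide may then open the ring instead, and the resorcylic acid so formed would be lost by decarboxylation. The fallback changes the order of events so that the ring is opened on an aryl ether and not on a phenoxide, and sets out from 8. Allylation of its only free hydroxyl (allyl bromide, K2CO3, acetone, rt), which needs no selectivity, gives 2,2-dimethyl-7-(prop-2-en-1-yloxy)-5-propyl-4H-1,3-benzodioxin-4-one F3. Opening of F3 with benzyl alcohol and Cs2CO3 in THF at 60 °C then gives the benzyl ester with the 2-OH free and O-4 already allylated. The fallback comes back to the route at 10 and bypasses steps 5 and 6.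

Step 3. Deprotonation may be incomplete or misdirected, giving acylation at the central CH2 or on oxygen. The dianion may be quenched by proton transfer from the more acidic product, and the sensitive diketo-dioxinone may degrade during work-up. The fallback replaces the dianion by a regiodefined malonate-type enolate and sets out from 1. The lithium dienolate of 1 is acylated with prop-2-en-1-yl 3-chloro-3-oxopropanoate to give prop-2-en-1-yl 4-(2,2-dimethyl-4-oxo-4H-1,3-dioxin-6-yl)-3-oxobutanoate F4. Its magnesium enolate (MgCl2, pyridine, CH2Cl2, 0 °C) is C-acylated by butanoyl chloride 4 at the carbon between ketone and ester, giving prop-2-en-1-yl 2-butanoyl-4-(2,2-dimethyl-4-oxo-4H-1,3-dioxin-6-yl)-3-oxobutanoate F5. Pd(PPh3)4 and morpholine in THF then remove the allyl group, and the acid loses CO2. The fallback comes back to the route at 6 and bypasses steps 1 to 3.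

**Further compounds**

F1 | step 9 | 7-(benzyloxy)-2,2-dimethyl-5-propyl-4H-1,3-benzodioxin-4-one | CCCc1cc(OCc2ccccc2)cc2OC(C)(C)OC(=O)c12
F2 | step 9 | 4-(benzyloxy)-2-hydroxy-6-propylbenzoic acid | CCCc1cc(OCc2ccccc2)cc(O)c1C(=O)O
F3 | step 5 | 2,2-dimethyl-7-(prop-2-en-1-yloxy)-5-propyl-4H-1,3-benzodioxin-4-one | CCCc1cc(OCC=C)cc2OC(C)(C)OC(=O)c12
F4 | step 3 | prop-2-en-1-yl 4-(2,2-dimethyl-4-oxo-4H-1,3-dioxin-6-yl)-3-oxobutanoate | C=CCOC(=O)CC(=O)CC1=CC(=O)OC(C)(C)O1
F5 | step 3 | prop-2-en-1-yl 2-butanoyl-4-(2,2-dimethyl-4-oxo-4H-1,3-dioxin-6-yl)-3-oxobutanoate | CCCC(=O)C(C(=O)OCC=C)C(=O)CC1=CC(=O)OC(C)(C)O1
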